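**Retrosynthetic overview**
1. Numbering: oxolane O1, C2–C5. Ring B is the aryl on C2 and carries the (R,R) arm ending in ring A. Ring C is the aryl on C5 and carries the (S,S) arm ending in ring D. Both arms are cut at their aryl O–CH bonds: SN2 etherification of the two differentiated phenols with the two enantiomeric lactate-derived keto tosylates, then one Felkin–Anh reduction of both ketones.
2. The oxolane is cut at C3–C4 (the 8–8′ bond): palladium hydride reductive cyclisation of the 1,6-enyne HC≡C–C2H(ring B)–O1–C5H(ring C)–CH=CH2, then face-selective hydrogenation of the C3 methylidene group.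
3. Enabling feature: the adjacent methyl-bearing ring carbons C3 and C4 lie between the two benzylic ether carbons C2 and C5, so C3–CH3 and C4–CH3 are the termini of an alkyne and an alkene tethered through O1. The cis aryl rings on C2 and C5 shield one ring face, which makes the alkyne end the 2,3-cis end and the alkene end the 4,5-trans end.
4. O1–C5 is cut next: iridium-catalysed branched-selective allylic etherification of a ring-C cinnamyl carbonate with an enantioenriched ring-B propargylic alcohol.
5. Ring order: the four benzene rings A–D are bought. The oxolane is the only ring made and is closed last.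

Key step: step 12

Assumption: in steps 10 and 11 the ligand antipode written is the one expected to give the drawn configuration. Both antipodes are sold, and the other one is taken if a test run shows the opposite sense.

Step 1
Reactants: 1 ethyl (S)-lactate
Product: 2 (2S)-2-hydroxy-N-methoxy-N-methylpropanamide
Conditions: MeNH(OMe)·HCl, i-PrMgCl, THF, −20 → 0 °C
Reagents that add atoms: N,O-dimethylhydroxylamine hydrochloride, CNOC.Cl
Why: Aminolysis of the ester by the chloromagnesium amide (Weinreb amide synthesis); no bond at the stereocentre is broken and the magnesium alkoxide formed first suppresses enolisation, so the (S) configuration is kept.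

Step 2
Reactants: 2 (2S)-2-hydroxy-N-methoxy-N-methylpropanamide; 3 3,4-dimethoxyphenylmagnesium bromide
Product: 4 (2S)-1-(3,4-dimethoxyphenyl)-2-hydroxypropan-1-one
Conditions: 3 (3 equiv), THF, 0 °C → rt; aq NH4Cl
Reagents that add atoms: none
Why: Grignard addition to a Weinreb amide: the first equivalent deprotonates the hydroxyl group, the second adds only once because the chelated tetrahedral intermediate survives until work-up, and the stereocentre is retained.

Step 3
Reactants: 4 (2S)-1-(3,4-dimethoxyphenyl)-2-hydroxypropan-1-one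
Product: 5 (2S)-1-(3,4-dimethoxyphenyl)-1-oxopropan-2-yl 4-methylbenzenesulfonate
Conditions: TsCl, Et3N, DMAP (cat.), CH2Cl2, 0 °C
Reagents that add atoms: 4-toluenesulfonyl chloride, Cc1ccc(cc1)S(=O)(=O)Cl
Why: O-Sulfonylation of a secondary alcohol, which does not break the C–O bond and so keeps the (S) configuration while creating an α-keto leaving group for SN2 displacement.

Step 4
Reactants: 6 methyl (R)-lactate
Product: 7 (2R)-2-hydroxy-N-methoxy-N-methylpropanamide
Conditions: MeNH(OMe)·HCl, i-PrMgCl, THF, −20 → 0 °C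
Reagents that add atoms: N,O-dimethylhydroxylamine hydrochloride, CNOC.Cl
Why: Weinreb amide synthesis as in step 1, in the mirror-image series, with retention of the (R) centre.

Step 5
Reactants: 7 (2R)-2-hydroxy-N-methoxy-N-methylpropanamide; 3 3,4-dimethoxyphenylmagnesium bromide
Product: 8 (2R)-1-(3,4-dimethoxyphenyl)-2-hydroxypropan-1-one
Conditions: 3 (3 equiv), THF, 0 °C → rt; aq NH4Cl
Reagents that add atoms: none
Why: Grignard addition to a Weinreb amide as in step 2, with retention of the (R) centre.

Step 6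
Reactants: 8 (2R)-1-(3,4-dimethoxyphenyl)-2-hydroxypropan-1-one
Product: 9 (2R)-1-(3,4-dimethoxyphenyl)-1-oxopropan-2-yl 4-methylbenzenesulfonate
Conditions: TsCl, Et3N, DMAP (cat.), CH2Cl2, 0 °C
Reagents that add atoms: 4-toluenesulfonyl chloride, Cc1ccc(cc1)S(=O)(=O)Cl
Why: O-Sulfonylation with retention, as in step 3.

Step 7
Reactants: 10 methyl ferulate, methyl (E)-3-(4-hydroxy-3-methoxyphenyl)prop-2-enoate
Product: 11 methyl (E)-3-[3-methoxy-4-(triisopropylsilyloxy)phenyl]prop-2-enoate
Conditions: i-Pr3SiCl, imidazole, DMF, rt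
Reagents that add atoms: chlorotriisopropylsilane, CC(C)[Si](Cl)(C(C)C)C(C)C
Why: Silyl ether formation on the phenol; the bulky silyl group is orthogonal to the benzyl ether on ring B and should survive the later alkoxide, carbonate, silane and hydrogenation conditions.

Step 8
Reactants: 11 methyl (E)-3-[3-methoxy-4-(triisopropylsilyloxy)phenyl]prop-2-enoate
Product: 12 (E)-3-[3-methoxy-4-(triisopropylsilyloxy)phenyl]prop-2-en-1-ol
Conditions: i-Bu2AlH (2.5 equiv), CH2Cl2, −78 °C; Rochelle salt
Reagents that add atoms: none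
Why: 1,2-Reduction of an α,β-unsaturated ester by i-Bu2AlH to the allylic alcohol, which leaves the (E) double bond in place.

Step 9
Reactants: 12 (E)-3-[3-methoxy-4-(triisopropylsilyloxy)phenyl]prop-2-en-1-ol
Product: 13 tert-butyl (E)-3-[3-methoxy-4-(triisopropylsilyloxy)phenyl]prop-2-en-1-yl carbonate
Conditions: n-BuLi, THF, −78 °C; Boc2O, −78 °C → rt
Reagents that add atoms: di-tert-butyl dicarbonate, CC(C)(C)OC(=O)OC(=O)OC(C)(C)C
Why: O-Acylation of the lithium alkoxide (carbonate formation); the tert-butyl carbonate is chosen because the tert-butoxide it releases in step 11 is too hindered to compete as a nucleophile.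

Step 10
Reactants: 14 4-(benzyloxy)-3-methoxybenzaldehyde; 15 ethynyltrimethylsilane
Product: 16 (1R)-1-[4-(benzyloxy)-3-methoxyphenyl]-3-(trimethylsilyl)prop-2-yn-1-ol
Conditions: Me2Zn (3 equiv), 15 (3 equiv), (S,S)-ProPhenol (10 mol %), Ph3P=O (20 mol %), toluene, 4 °C
Reagents that add atoms: none
Why: Catalytic asymmetric alkynylation of an aldehyde by an alkynylzinc reagent on a dinuclear zinc–ProPhenol catalyst, in which the ligand selects the aldehyde face and sets the carbinol carbon as (R), spatially the C2 configuration of the target.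

Step 11
Reactants: 16 (1R)-1-[4-(benzyloxy)-3-methoxyphenyl]-3-(trimethylsilyl)prop-2-yn-1-ol; 13 tert-butyl (E)-3-[3-methoxy-4-(triisopropylsilyloxy)phenyl]prop-2-en-1-yl carbonate
Product: 18 (1S)-1-[4-(benzyloxy)-3-methoxyphenyl]prop-2-ynyl (1R)-1-[3-methoxy-4-(triisopropylsilyloxy)phenyl]prop-2-enyl ether, via C-silyl enyne ether 17 (not isolated)
Conditions: 16, n-BuLi, CuI, THF, 0 °C; 13, [Ir(cod)Cl]2 (2 mol %), (Ra,Rc,Rc)-O,O′-(1,1′-binaphthyl-2,2′-diyl)-N,N-bis(1-phenylethyl)phosphoramidite (4 mol %), THF, rt; aq NH4Cl/NH3 wash; crude 17, K2CO3 (cat.), MeOH, rt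
Reagents that add atoms: none
Why: Iridium-catalysed asymmetric allylic etherification: the copper alkoxide attacks the aryl-substituted terminus of the π-allyliridium intermediate (branched selectivity) and the phosphoramidite sets C5 as (R) under catalyst control, C2 being untouched (its descriptor changes from R to S only through the priority change when base-catalysed methanolysis removes the C-silyl group).

Step 12
Reactants: 18 (1S)-1-[4-(benzyloxy)-3-methoxyphenyl]prop-2-ynyl (1R)-1-[3-methoxy-4-(triisopropylsilyloxy)phenyl]prop-2-enyl ether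
Product: 19 (2S,4R,5R)-2-[4-(benzyloxy)-3-methoxyphenyl]-4-methyl-3-methylidene-5-[3-methoxy-4-(triisopropylsilyloxy)phenyl]oxolane
Conditions: Pd2(dba)3·CHCl3 (2.5 mol %), P(o-tol)3 (10 mol %), AcOH (2 equiv), Et3SiH (5 equiv), toluene, rt
Reagents that add atoms: none
Why: Zerovalent palladium and AcOH give H–Pd–OAc, which hydropalladates the terminal alkyne of 18 with Pd on the internal carbon C3; the alkenyl–Pd bond then adds across C4=CH2 and the primary alkyl–Pd is cleaved by Et3SiH, so that the C3–C4 bond, the C4 methyl group and the C3 methylidene group arise in one catalytic cycle. The closest known reaction type is the palladium hydride-catalysed reductive cyclisation of 1,6-enynes with a silane, which is established for allyl propargyl ethers that carry a terminal alkyne and a terminal alkene. The oxolane is closed by a 5-exo-trig migratory insertion (syn carbopalladation) that forms C3–C4, a tethered and reductive counterpart of the biosynthetic 8–8′ coupling. The one new stereocentre, C4, is controlled by the neighbouring C5 centre: in the envelope-like transition state both aryl rings lie pseudo-equatorial and the CH2–Pd arm turns away from ring C, which places the C4 methyl trans to the C5 aryl and on the face opposite to both aryl rings. The step needs hydropalladation of the alkyne before the alkene, silane capture faster than β-hydride elimination to the 3,4-dimethylidene diene, and no ionisation of the allylic or propargylic C–O bonds. These are secured by the higher affinity of Pd–H for the terminal alkyne, by the excess of Et3SiH, and by the poor leaving-group quality of an alkoxide in weakly acidic medium at room temperature.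

Step 13
Reactants: 19 (2S,4R,5R)-2-[4-(benzyloxy)-3-methoxyphenyl]-4-methyl-3-methylidene-5-[3-methoxy-4-(triisopropylsilyloxy)phenyl]oxolane
Product: 21 4-[(2S,3R,4R,5R)-5-(3-methoxy-4-triisopropylsilyloxyphenyl)-3,4-dimethyloxolan-2-yl]-2-methoxyphenol, via benzyl ether 20 (not isolated)
Conditions: H2 (1 atm), 10 % Pd/C, EtOAc–EtOH, rt
Reagents that add atoms: none
Why: Heterogeneous syn hydrogenation should deliver H2 to the C3 methylidene from the ring face that carries only the C4 methyl, because the other face is blocked by the cis aryl rings on C2 and C5; this sets C3 as (R) with its methyl cis to ring B and trans to the C4 methyl, and the same catalyst then cleaves the benzyl ether by hydrogenolysis.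

Step 14
Reactants: 21 4-[(2S,3R,4R,5R)-5-(3-methoxy-4-triisopropylsilyloxyphenyl)-3,4-dimethyloxolan-2-yl]-2-methoxyphenol; 5 (2S)-1-(3,4-dimethoxyphenyl)-1-oxopropan-2-yl 4-methylbenzenesulfonate
Product: 22 (2R)-1-(3,4-dimethoxyphenyl)-2-{2-methoxy-4-[(2S,3R,4R,5R)-5-(3-methoxy-4-triisopropylsilyloxyphenyl)-3,4-dimethyloxolan-2-yl]phenoxy}propan-1-one
Conditions: Cs2CO3, MeCN, rt
Reagents that add atoms: none
Why: Williamson-type SN2 etherification of the caesium phenoxide at the α-keto tosylate with inversion, (S)-5 giving the (R)-aryl ether; the mild base should avoid enolisation of the product ketone.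

Step 15
Reactants: 22 (2R)-1-(3,4-dimethoxyphenyl)-2-{2-methoxy-4-[(2S,3R,4R,5R)-5-(3-methoxy-4-triisopropylsilyloxyphenyl)-3,4-dimethyloxolan-2-yl]phenoxy}propan-1-one
Product: 23 (2R)-1-(3,4-dimethoxyphenyl)-2-{4-[(2S,3R,4R,5R)-5-(4-hydroxy-3-methoxyphenyl)-3,4-dimethyloxolan-2-yl]-2-methoxyphenoxy}propan-1-one
Conditions: Bu4NF, AcOH (1:1), THF, 0 °C
Reagents that add atoms: none
Why: Fluoride-induced cleavage of the aryl silyl ether; buffering by AcOH keeps the medium non-basic so that the epimerisable α-aryloxy ketone centre is preserved.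

Step 16
Reactants: 23 (2R)-1-(3,4-dimethoxyphenyl)-2-{4-[(2S,3R,4R,5R)-5-(4-hydroxy-3-methoxyphenyl)-3,4-dimethyloxolan-2-yl]-2-methoxyphenoxy}propan-1-one; 9 (2R)-1-(3,4-dimethoxyphenyl)-1-oxopropan-2-yl 4-methylbenzenesulfonate
Product: 24 bis-ketone (2R)-1-(3,4-dimethoxyphenyl)-2-{4-[(2S,3R,4R,5R)-5-{4-[(2S)-1-(3,4-dimethoxyphenyl)-1-oxopropan-2-yl]oxy-3-methoxyphenyl}-3,4-dimethyloxolan-2-yl]-2-methoxyphenoxy}propan-1-one
Conditions: Cs2CO3, MeCN, rt
Reagents that add atoms: none
Why: Williamson-type SN2 etherification with inversion, (R)-9 giving the (S)-aryl ether on ring C, so that the mirror-image arm ends up on the 4,5-trans end of the oxolane.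

Step 17
Reactants: 24 bis-ketone
Product: 25 target, (1R,2R)-1-(3,4-dimethoxyphenyl)-2-{4-[(2S,3R,4R,5R)-5-{4-[(1S,2S)-1-(3,4-dimethoxyphenyl)-1-hydroxypropan-2-yl]oxy-3-methoxyphenyl}-3,4-dimethyloxolan-2-yl]-2-methoxyphenoxy}propan-1-ol
Conditions: Bu4NBH4, CH2Cl2–MeOH, −40 → 0 °C
Reagents that add atoms: none
Why: Substrate-controlled borohydride reduction under the polar Felkin–Anh model: with a non-chelating ammonium counter-ion, hydride attacks each ketone anti to its aryloxy group, so the (R)-ether gives the (1R,2R)-threo arm and the (S)-ether the (1S,2S)-threo arm in one operation, an achiral reagent being the right choice because the two arms are mirror images.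

**Compound list**
1 | ethyl (S)-lactate | C[C@H](O)C(=O)OCC | starting material
2 | (2S)-2-hydroxy-N-methoxy-N-methylpropanamide | C[C@H](O)C(=O)N(C)OC | intermediate
3 | 3,4-dimethoxyphenylmagnesium bromide (THF solution) | COc1ccc([Mg]Br)cc1OC | starting material
4 | (2S)-1-(3,4-dimethoxyphenyl)-2-hydroxypropan-1-one | C[C@H](O)C(=O)c1ccc(OC)c(OC)c1 | intermediate
5 | (2S)-1-(3,4-dimethoxyphenyl)-1-oxopropan-2-yl 4-methylbenzenesulfonate | C[C@H](OS(=O)(=O)c1ccc(C)cc1)C(=O)c1ccc(OC)c(OC)c1 | intermediate
6 | methyl (R)-lactate | C[C@@H](O)C(=O)OC | starting material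
7 | (2R)-2-hydroxy-N-methoxy-N-methylpropanamide | C[C@@H](O)C(=O)N(C)OC | intermediate
8 | (2R)-1-(3,4-dimethoxyphenyl)-2-hydroxypropan-1-one | C[C@@H](O)C(=O)c1ccc(OC)c(OC)c1 | intermediate
9 | (2R)-1-(3,4-dimethoxyphenyl)-1-oxopropan-2-yl 4-methylbenzenesulfonate | C[C@@H](OS(=O)(=O)c1ccc(C)cc1)C(=O)c1ccc(OC)c(OC)c1 | intermediate
10 | methyl ferulate | COC(=O)/C=C/c1ccc(O)c(OC)c1 | starting material
11 | methyl (E)-3-[3-methoxy-4-(triisopropylsilyloxy)phenyl]prop-2-enoate | COC(=O)/C=C/c1ccc(O[Si](C(C)C)(C(C)C)C(C)C)c(OC)c1 | intermediate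
12 | (E)-3-[3-methoxy-4-(triisopropylsilyloxy)phenyl]prop-2-en-1-ol | OC/C=C/c1ccc(O[Si](C(C)C)(C(C)C)C(C)C)c(OC)c1 | intermediate
13 | tert-butyl (E)-3-[3-methoxy-4-(triisopropylsilyloxy)phenyl]prop-2-en-1-yl carbonate | CC(C)(C)OC(=O)OC/C=C/c1ccc(O[Si](C(C)C)(C(C)C)C(C)C)c(OC)c1 | intermediate
14 | 4-(benzyloxy)-3-methoxybenzaldehyde | COc1cc(C=O)ccc1OCc1ccccc1 | starting material
15 | ethynyltrimethylsilane | C#C[Si](C)(C)C | starting material
16 | (1R)-1-[4-(benzyloxy)-3-methoxyphenyl]-3-(trimethylsilyl)prop-2-yn-1-ol | COc1cc(ccc1OCc1ccccc1)[C@@H](O)C#C[Si](C)(C)C | intermediate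
17 | (1R)-1-[4-(benzyloxy)-3-methoxyphenyl]-3-(trimethylsilyl)prop-2-ynyl (1R)-1-[3-methoxy-4-(triisopropylsilyloxy)phenyl]prop-2-enyl ether | COc1cc(ccc1OCc1ccccc1)[C@H](C#C[Si](C)(C)C)O[C@@H](c1ccc(O[Si](C(C)C)(C(C)C)C(C)C)c(OC)c1)C=C | intermediate
18 | (1S)-1-[4-(benzyloxy)-3-methoxyphenyl]prop-2-ynyl (1R)-1-[3-methoxy-4-(triisopropylsilyloxy)phenyl]prop-2-enyl ether | COc1cc(ccc1OCc1ccccc1)[C@H](C#C)O[C@@H](c1ccc(O[Si](C(C)C)(C(C)C)C(C)C)c(OC)c1)C=C | intermediate
19 | (2S,4R,5R)-2-[4-(benzyloxy)-3-methoxyphenyl]-4-methyl-3-methylidene-5-[3-methoxy-4-(triisopropylsilyloxy)phenyl]oxolane | COc1cc(ccc1OCc1ccccc1)[C@H]1O[C@@H](c2ccc(O[Si](C(C)C)(C(C)C)C(C)C)c(OC)c2)[C@H](C)C1=C | intermediate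
20 | (2S,3R,4R,5R)-2-[4-(benzyloxy)-3-methoxyphenyl]-3,4-dimethyl-5-[3-methoxy-4-(triisopropylsilyloxy)phenyl]oxolane | COc1cc(ccc1OCc1ccccc1)[C@H]1O[C@@H](c2ccc(O[Si](C(C)C)(C(C)C)C(C)C)c(OC)c2)[C@H](C)[C@H]1C | intermediate
21 | 4-[(2S,3R,4R,5R)-5-(3-methoxy-4-triisopropylsilyloxyphenyl)-3,4-dimethyloxolan-2-yl]-2-methoxyphenol | COc1cc(ccc1O)[C@H]1O[C@@H](c2ccc(O[Si](C(C)C)(C(C)C)C(C)C)c(OC)c2)[C@H](C)[C@H]1C | intermediate
22 | ring-B (R)-keto ether, ring C still silylated | COc1cc(ccc1O[C@H](C)C(=O)c1ccc(OC)c(OC)c1)[C@H]1O[C@@H](c2ccc(O[Si](C(C)C)(C(C)C)C(C)C)c(OC)c2)[C@H](C)[C@H]1C | intermediate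
23 | ring-B (R)-keto ether, ring C free phenol | COc1cc(ccc1O[C@H](C)C(=O)c1ccc(OC)c(OC)c1)[C@H]1O[C@@H](c2ccc(O)c(OC)c2)[C@H](C)[C@H]1C | intermediate
24 | bis-ketone, (R)-keto ether on ring B and (S)-keto ether on ring C | COc1cc(ccc1O[C@H](C)C(=O)c1ccc(OC)c(OC)c1)[C@H]1O[C@@H](c2ccc(O[C@@H](C)C(=O)c3ccc(OC)c(OC)c3)c(OC)c2)[C@H](C)[C@H]1C | intermediate
25 | CNP0116650.16 | COc1ccc([C@@H](O)[C@@H](C)Oc2ccc([C@H]3O[C@@H](c4ccc(O[C@@H](C)[C@@H](O)c5ccc(OC)c(OC)c5)c(OC)c4)[C@H](C)[C@H]3C)cc2OC)cc1OC | target

**Step count and risks**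
Total step count: 17. Longest linear sequence: 10 steps (10 → 25 through steps 7, 8, 9, 11, 12, 13, 14, 15, 16, 17).

**Steps most likely to fail**

1. **Step 11.**
   - Risk: attack of the hindered secondary alkoxide may be slow. Branched/linear selectivity and catalyst control may erode with the electron-rich cinnamyl unit.
   - Fallback: it sets out from 13 and sets the stereocentre first with a small nucleophile. Iridium-catalysed allylic hydroxylation with aqueous KHCO3 (same iridium catalyst) should give (1R)-1-[3-methoxy-4-(triisopropylsilyloxy)phenyl]prop-2-en-1-ol F1. ClCO2Me/pyridine then converts it into the branched methyl carbonate F2. A stereospecific rhodium-catalysed allylic etherification of F2 with the copper alkoxide of 16 [RhCl(PPh3)3, P(OMe)3, THF, net retention] comes back to the route at 17, and K2CO3/MeOH leads on to 18.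

2. **Step 12.**
   - Risk: β-hydride elimination may outrun silane capture. The alkyne may be hydrosilylated, or palladium may ionise an allylic C–O bond.
   - Fallback: it sets out from 18 and replaces the organopalladium cycle by a radical chain. With Bu3SnH and Et3B/air in toluene, the stannyl radical adds to the alkyne terminus, the alkenyl radical at C3 closes 5-exo-trig onto C4, and the primary radical takes hydrogen from the stannane. This should give the 3-[(tributylstannyl)methylidene]oxolane F3. Protodestannylation (HCl in Et2O, CH2Cl2, −78 °C) comes back to the route at 19.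

3. **Step 13.**
   - Risk: the double bond may migrate on palladium before hydrogen delivery. Facial selectivity may be insufficient, or the ring benzylic C–O bonds may be hydrogenolysed.

**Further compounds**
F1 | step 11 | (1R)-1-[3-methoxy-4-(triisopropylsilyloxy)phenyl]prop-2-en-1-ol | O[C@@H](c1ccc(O[Si](C(C)C)(C(C)C)C(C)C)c(OC)c1)C=C
F2 | step 11 | methyl (1R)-1-[3-methoxy-4-(triisopropylsilyloxy)phenyl]prop-2-en-1-yl carbonate | COC(=O)O[C@@H](c1ccc(O[Si](C(C)C)(C(C)C)C(C)C)c(OC)c1)C=C
F3 | step 12 | (2R,4R,5R)-2-[4-(benzyloxy)-3-methoxyphenyl]-4-methyl-5-[3-methoxy-4-(triisopropylsilyloxy)phenyl]-3-[(tributylstannyl)methylidene]oxolane, E/Z mixture, same ring geometry as 19 (C2 descriptor changes by priority only) | COc1cc(ccc1OCc1ccccc1)[C@H]1O[C@@H](c2ccc(O[Si](C(C)C)(C(C)C)C(C)C)c(OC)c2)[C@H](C)C1=C[Sn](CCCC)(CCCC)CCCC
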